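**Assumption:** the target has no stereocentre and its only C=C is endocyclic, so it is achiral and "single enantiomer" has no consequence. The one stereocentre that appears on the way (C3 of 9) is formed racemic and is erased in the last step.

**Retrosynthetic overview**
1. Target 13 ⇐ α,β-dehydrogenation (C3–C4) of the 3-aroylisochroman 9.
2. 9 ⇐ hetero-Diels–Alder of the symmetric, non-aromatic 4,5-dimethoxy-o-quinodimethane 8 with the aldehyde C=O of arylglyoxal 6. This makes C3–C4 and C1–O2 in one operation.
3. 8 ⇐ symmetric dibromide 3 ⇐ veratrole 1 (double bromomethylation); 6 ⇐ 2',4'-dimethoxyacetophenone 4 (Riley oxidation).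
4. Ring order: both benzene rings are bought; the pyran ring is the only ring formed (step 3).

**Route**

Step 1
Reactants: 1 veratrole (1,2-dimethoxybenzene)
Product: 3 1,2-bis(bromomethyl)-4,5-dimethoxybenzene, via 4-(bromomethyl)-1,2-dimethoxybenzene 2 (not isolated)
Conditions: (CH2O)n (2.5 equiv), 33% HBr/AcOH, rt 24 h then 60 °C 1 h; filter, recrystallise
Reagents that add atoms: paraformaldehyde (as formaldehyde, C=O); hydrogen bromide (Br)
Why: Double Blanc-type bromomethylation (electrophilic aromatic substitution); each CH2Br enters para to one OMe, so the symmetric 4,5-product forms; no stereocentre.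

Step 2
Reactants: 4 1-(2,4-dimethoxyphenyl)ethanone
Product: 6 2-(2,4-dimethoxyphenyl)-2-oxoacetaldehyde, via 2,2-dihydroxy-1-(2,4-dimethoxyphenyl)ethanone 5 (not isolated)
Conditions: SeO2 (1.3 equiv), dioxane/H2O 30:1, reflux, 8 h; filter Se; crude hydrate dried by toluene azeotrope (Dean–Stark), used at once
Reagents that add atoms: selenium dioxide (O=[Se]=O)
Why: Riley oxidation of an aryl methyl ketone to the arylglyoxal, which sits as its hydrate in wet dioxane and is dehydrated before use; no stereocentre.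

Step 3
Reactants: 3 1,2-bis(bromomethyl)-4,5-dimethoxybenzene; 6 2-(2,4-dimethoxyphenyl)-2-oxoacetaldehyde
Product: 9 (±)-(6,7-dimethoxy-3,4-dihydro-1H-isochromen-3-yl)(2,4-dimethoxyphenyl)methanone, via 1,2-bis(iodomethyl)-4,5-dimethoxybenzene 7 (not isolated), via 4,5-dimethoxy-o-quinodimethane 8 (not isolated)
Conditions: NaI (5 equiv), 6 (2.5 equiv), 4 Å MS, DMF, 70 °C, 3 added over 6 h by syringe pump; aq. Na2S2O3 work-up
Reagents that add atoms: none
Why: Cava-type iodide-induced 1,4-elimination dearomatises the symmetric dibromide to o-quinodimethane 8, which undergoes a rearomatisation-driven hetero-Diels–Alder reaction with the activated aldehyde C=O of 6 (the aryl ketone C=O is deactivated and hindered). The symmetric diene removes any regiochemical question, and the new C3 stereocentre forms racemic, which does not matter because step 4 removes it.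

Step 4
Reactants: 9 (±)-(6,7-dimethoxy-3,4-dihydro-1H-isochromen-3-yl)(2,4-dimethoxyphenyl)methanone
Product: 13 (6,7-dimethoxy-1H-isochromen-3-yl)(2,4-dimethoxyphenyl)methanone, via lithium enolate of 9 10 (not isolated), via (±)-[6,7-dimethoxy-3-(phenylselanyl)-3,4-dihydro-1H-isochromen-3-yl](2,4-dimethoxyphenyl)methanone 11 (not isolated), via the corresponding selenoxide 12 (not isolated)
Conditions: LiHMDS (1.1 equiv), THF, −78 °C; PhSeBr (1.1 equiv), −78 °C; crude selenide then 30% H2O2, pyridine, CH2Cl2, 0 °C → rt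
Reagents that add atoms: none
Why: Reich selenoxide dehydrogenation; C3 is the only enolisable position, and syn-elimination of the selenoxide can only take a benzylic C4–H, giving the conjugated C3=C4 enone; the C3 stereocentre is destroyed and none is created.

**Compound list**
1 | veratrole (1,2-dimethoxybenzene) | COc1ccccc1OC | starting material
2 | 4-(bromomethyl)-1,2-dimethoxybenzene | COc1ccc(CBr)cc1OC | intermediate (not isolated)
3 | 1,2-bis(bromomethyl)-4,5-dimethoxybenzene | COc1cc(CBr)c(CBr)cc1OC | intermediate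
4 | 1-(2,4-dimethoxyphenyl)ethanone (2',4'-dimethoxyacetophenone) | COc1ccc(C(C)=O)c(OC)c1 | starting material
5 | 2,2-dihydroxy-1-(2,4-dimethoxyphenyl)ethanone (glyoxal hydrate) | COc1ccc(C(=O)C(O)O)c(OC)c1 | intermediate (not isolated)
6 | 2-(2,4-dimethoxyphenyl)-2-oxoacetaldehyde | COc1ccc(C(=O)C=O)c(OC)c1 | intermediate
7 | 1,2-bis(iodomethyl)-4,5-dimethoxybenzene | COc1cc(CI)c(CI)cc1OC | intermediate (not isolated)
8 | 4,5-dimethoxy-o-quinodimethane (2,3-dimethoxy-5,6-dimethylidenecyclohexa-1,3-diene) | C=C1C=C(OC)C(OC)=CC1=C | intermediate (not isolated)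
9 | (±)-(6,7-dimethoxy-3,4-dihydro-1H-isochromen-3-yl)(2,4-dimethoxyphenyl)methanone, racemic | COc1ccc(C(=O)C2Cc3cc(OC)c(OC)cc3CO2)c(OC)c1 | intermediate
10 | lithium enolate of 9 (enolate geometry not relevant) | [Li+].COc1ccc(C([O-])=C2Cc3cc(OC)c(OC)cc3CO2)c(OC)c1 | intermediate (not isolated)
11 | (±)-[6,7-dimethoxy-3-(phenylselanyl)-3,4-dihydro-1H-isochromen-3-yl](2,4-dimethoxyphenyl)methanone, racemic | COc1ccc(C(=O)C2([Se]c4ccccc4)Cc3cc(OC)c(OC)cc3CO2)c(OC)c1 | intermediate (not isolated)
12 | selenoxide of 11 (mixture of diastereomers at Se, racemic) | COc1ccc(C(=O)C2([Se](=O)c4ccccc4)Cc3cc(OC)c(OC)cc3CO2)c(OC)c1 | intermediate (not isolated)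
13 | (6,7-dimethoxy-1H-isochromen-3-yl)(2,4-dimethoxyphenyl)methanone, achiral | COc1ccc(C(=O)C2=Cc3cc(OC)c(OC)cc3CO2)c(OC)c1 | target

**Totals**
Total step count: 4. Longest linear sequence: 3 (1 → 3 → 9 → 13).

**Steps most likely to fail, with fallbacks**

Step 3 (most risky). The o-quinodimethane may dimerise or polymerise faster than it adds to a C=O dienophile, and the I2 formed may interfere. The fallback replaces the cycloaddition by a stepwise ionic double alkylation. It sets out from 3 (partner made from 4) and comes back at 9.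
- Ketone 4 is α-hydroxylated under Moriarty conditions (PhI(OAc)2, KOH, MeOH, 0 °C → rt) to 2-(2,4-dimethoxyphenyl)-2,2-dimethoxyethan-1-ol F1.
- Aqueous HCl/THF hydrolyses the ketal to 2-hydroxy-1-(2,4-dimethoxyphenyl)ethanone F2.
- F2 is O-alkylated with excess 3 (3 equiv, Ag2O, CH2Cl2, rt) to 2-{[2-(bromomethyl)-4,5-dimethoxyphenyl]methoxy}-1-(2,4-dimethoxyphenyl)ethanone F3.
- LiHMDS in dilute THF (−78 → 0 °C) closes the ring by 6-exo-tet enolate C-alkylation to give 9.

Step 4. Perseleninic acid formed from excess H2O2 may epoxidise the electron-rich enol ether, or the α-alkoxy selenide may ionise. The fallback is a Saegusa–Ito dehydrogenation, with no peroxide. It sets out from 9 and comes back at 13.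
- Soft enolisation of 9 (TMSOTf, Et3N, CH2Cl2, 0 °C) gives [(6,7-dimethoxy-1H-isochromen-3(4H)-ylidene)(2,4-dimethoxyphenyl)methoxy]trimethylsilane F4 (E/Z mixture, geometry of no consequence).
- Pd(OAc)2 (1 equiv) in MeCN at rt palladates C3, and β-hydride elimination from C4 gives 13.

Step 2. Risks are over-oxidation to the arylglyoxylic acid, colloidal selenium that is hard to remove, and a hydrate that is hard to dry. The fallback is halogenation followed by Kornblum oxidation. It sets out from 4 and comes back at 6 (through hydrate 5).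
- CuBr2 (2 equiv) in EtOAc/CHCl3 at reflux brominates 4 selectively at the α-carbon to 2-bromo-1-(2,4-dimethoxyphenyl)ethanone F5.
- DMSO with NaHCO3 (rt → 50 °C) converts F5 into the glyoxal, obtained as 5 after aqueous work-up and dried azeotropically to 6.

**Further compounds**
F1 | step 3 | 2-(2,4-dimethoxyphenyl)-2,2-dimethoxyethan-1-ol | COc1ccc(C(OC)(OC)CO)c(OC)c1
F2 | step 3 | 2-hydroxy-1-(2,4-dimethoxyphenyl)ethanone | COc1ccc(C(=O)CO)c(OC)c1
F3 | step 3 | 2-{[2-(bromomethyl)-4,5-dimethoxyphenyl]methoxy}-1-(2,4-dimethoxyphenyl)ethanone | COc1ccc(C(=O)COCc2cc(OC)c(OC)cc2CBr)c(OC)c1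
F4 | step 4 | [(6,7-dimethoxy-1H-isochromen-3(4H)-ylidene)(2,4-dimethoxyphenyl)methoxy]trimethylsilane (E/Z mixture) | COc1ccc(C(O[Si](C)(C)C)=C2Cc3cc(OC)c(OC)cc3CO2)c(OC)c1
F5 | step 2 | 2-bromo-1-(2,4-dimethoxyphenyl)ethanone | COc1ccc(C(=O)CBr)c(OC)c1
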